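**Plan**

- Retrosynthesis: the target is cut first at the bond between the bridging CH2 and C6 of ring A (the cyclohexadienone). Ring B (the arene) is then cut at the aryl–C(=O)Pr bond, at the C–CH3 bond between its two oxygens, and last at the two ring bonds flanking one phenol carbon, which is traced back to CO.
- Enabling feature: ring B carries two oxygens meta to each other, one on the carbon next to the CH2-bearing carbon and one on the carbon next to the butanoyl-bearing carbon. A 3-butanoyloxy-1,4-enyne plus CO gives exactly this pattern, the ester oxygen and the CO oxygen becoming the two phenol oxygens.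
- Forward, ring B: an open-chain E-enyne butanoate is assembled by Wittig olefination, ethynyl addition and esterification, and ring B is closed from it by rhodium-catalysed acyloxy shift and carbonylative benzannulation.
- Ring B is finished by ortho-methylation (sulfonium ylide shift, then desulfurisation), photo-Fries transfer of the butanoyl group from O to C, and desilylation. The methyl is placed before the Fries shift so that only one ortho carbon is left for the acyl group.
- Ring A comes from phloroglucinol by C-acylation and geminal C-methylation; the two rings are joined last through the benzylic carbon of ring B.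
- Stereochemistry: the target has no stereocentre. The only stereo element on the way is the E-alkene of the enyne (stabilised ylide); the racemic carbinol centre vanishes on aromatisation.

Key step: step 4

Remark: ring A is written throughout in the enol tautomer of the target SMILES; its tautomers interconvert freely, and all chiral intermediates are racemic.

**Route**

Step 1
Reactants: 1 (tert-butyldimethylsilyloxy)acetaldehyde; 2 2-(triphenylphosphoranylidene)propanal
Product: 3 (E)-4-(tert-butyldimethylsilyloxy)-2-methylbut-2-enal
Conditions: PhMe, 80 °C
Reagents that add atoms: 2-(triphenylphosphoranylidene)propanal (2), CC(C=O)=P(c1ccccc1)(c1ccccc1)c1ccccc1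
Why: Wittig olefination with a formyl-stabilised ylide, which reacts only with the more electrophilic aliphatic aldehyde and, being stabilised, should give the E-trisubstituted enal.

Step 2
Reactants: 3 (E)-4-(tert-butyldimethylsilyloxy)-2-methylbut-2-enal; 4 ethynylmagnesium bromide
Product: 5 rac-(E)-6-(tert-butyldimethylsilyloxy)-4-methylhex-4-en-1-yn-3-ol
Conditions: THF, −78 to 0 °C; aq NH4Cl
Reagents that add atoms: ethynylmagnesium bromide (4), C#C[Mg]Br
Why: Grignard 1,2-addition of the hard alkynyl nucleophile to the enal carbonyl should give the secondary propargylic alcohol as a racemate, which is acceptable because this carbon later becomes an aromatic CH.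

Step 3
Reactants: 5 rac-(E)-6-(tert-butyldimethylsilyloxy)-4-methylhex-4-en-1-yn-3-ol; 6 butanoyl chloride
Product: 7 rac-(E)-6-(tert-butyldimethylsilyloxy)-4-methylhex-4-en-1-yn-3-yl butanoate
Conditions: Et3N, DMAP (cat.), CH2Cl2, 0 °C to rt
Reagents that add atoms: butanoyl chloride (6), CCCC(=O)Cl
Why: DMAP-catalysed acylation of a secondary alcohol with an acid chloride is routine and leaves the silyl ether, alkyne and alkene untouched.

Step 4
Reactants: 7 rac-(E)-6-(tert-butyldimethylsilyloxy)-4-methylhex-4-en-1-yn-3-yl butanoate; 8 carbon monoxide
Product: 11 4-(tert-butyldimethylsilyloxymethyl)-3-hydroxy-5-methylphenyl butanoate, via dienylketene 9 (not isolated), via cyclohexadienone tautomer 10 (not isolated)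
Conditions: [RhCl(CO)2]2 (5 mol %), CO (50 atm), CH2Cl2, 80 °C, autoclave
Reagents that add atoms: carbon monoxide (8), [C-]#[O+]
Why: Coordination of the terminal alkyne to monovalent rhodium makes its internal carbon electrophilic toward the ester carbonyl oxygen, and opening of the resulting dioxolenylium leaves the butanoyloxy group on that carbon and a rhodium carbene at the former alkyne terminus, conjugated with two C=C bonds. CO insertion into the carbene makes the first new ring bond (CO carbon to former alkyne terminus) and gives dienylketene 9 or its rhodacyclic equivalent; a thermal disrotatory six-electron electrocyclisation then makes the second ring bond (CO carbon to alkene terminus), closing ring B as a six-membered carbocycle, and dienone 10 tautomerises to phenol 11. The closest known reaction type is the [RhCl(CO)2]2-catalysed carbonylative five-plus-one annulation of terminal 3-acyloxy-1,4-enynes to resorcinol monoesters, which accepts trisubstituted alkenes; the allylic silyl ether is only a new spectator. No stereocentre remains, since the carbinol centre of 7 and the sp3 carbon of 10 both become aromatic. Two selectivities are required: a 1,2-shift of the butanoate instead of a 1,3-shift to an allene, which the unsubstituted alkyne terminus secures, and capture of the carbene by CO before it closes onto the alkene to a five-membered ring, which the CO pressure secures. With the E-alkene, H and not CH2OSi occupies the inside position of the closing triene, and the ester is expected to stay on the migrated oxygen, so the free hydroxyl lies next to the CH2OSi-bearing carbon.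

Step 5
Reactants: 11 4-(tert-butyldimethylsilyloxymethyl)-3-hydroxy-5-methylphenyl butanoate; 12 dimethyl sulfide
Product: 14 4-(tert-butyldimethylsilyloxymethyl)-3-hydroxy-5-methyl-2-(methylsulfanylmethyl)phenyl butanoate, via aryloxysulfonium chloride 13 (not isolated)
Conditions: Me2S, N-chlorosuccinimide, CH2Cl2, −25 °C; add 11; then Et3N, −25 °C to rt
Reagents that add atoms: dimethyl sulfide (12), CSC
Why: Gassman ortho-alkylation of a phenol, in which the aryloxysulfonium salt is deprotonated to its ylide and a [2,3]-sigmatropic shift followed by rearomatisation delivers CH2SMe to the only hydrogen-bearing carbon ortho to the free hydroxyl, i.e. the carbon between the two oxygens.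

Step 6
Reactants: 14 4-(tert-butyldimethylsilyloxymethyl)-3-hydroxy-5-methyl-2-(methylsulfanylmethyl)phenyl butanoate
Product: 15 4-(tert-butyldimethylsilyloxymethyl)-3-hydroxy-2,5-dimethylphenyl butanoate
Conditions: Raney Ni (neutral-washed), EtOH–THF, rt
Reagents that add atoms: none
Why: Raney Ni desulfurisation cleaves both C–S bonds far faster than it touches a benzylic silyl ether or an aryl ester, which turns the CH2SMe group into the ring methyl.

Step 7
Reactants: 15 4-(tert-butyldimethylsilyloxymethyl)-3-hydroxy-2,5-dimethylphenyl butanoate
Product: 16 1-[5-(tert-butyldimethylsilyloxymethyl)-2,4-dihydroxy-3,6-dimethylphenyl]butan-1-one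
Conditions: hν (254 nm, quartz), degassed cyclohexane, rt
Reagents that add atoms: none
Why: Photo-Fries rearrangement, in which the excited ester cleaves at the ArO–C(=O) bond and the caged acyl/aryloxyl radical pair recombines at an ortho carbon; only the one next to the ring methyl still carries hydrogen (the other ortho carbon holds the new methyl, the para carbon the CH2OSi group), the chelated ortho-hydroxy ketone formed is photostable, and the aprotic solvent disfavours light-induced loss of silanol from the ortho-hydroxybenzyl ether.

Step 8
Reactants: 16 1-[5-(tert-butyldimethylsilyloxymethyl)-2,4-dihydroxy-3,6-dimethylphenyl]butan-1-one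
Product: 17 1-[2,4-dihydroxy-5-(hydroxymethyl)-3,6-dimethylphenyl]butan-1-one
Conditions: Bu4NF, AcOH, THF, 0 °C
Reagents that add atoms: none
Why: Fluoride-induced desilylation of a primary silyl ether, buffered with AcOH so that the acidic phenols stay protonated and the salicyl alcohol is not pushed toward its quinone methide before the coupling partner is present.

Step 9
Reactants: 18 phloroglucinol; 6 butanoyl chloride
Product: 19 1-(2,4,6-trihydroxyphenyl)butan-1-one
Conditions: AlCl3 (4 equiv), CH2Cl2–PhNO2, 0 °C to rt; aq HCl
Reagents that add atoms: butanoyl chloride (6), CCCC(=O)Cl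
Why: Friedel–Crafts C-acylation of phloroglucinol, which should stop at the mono-ketone because the product is deactivated as its aluminium chelate.

Step 10
Reactants: 19 1-(2,4,6-trihydroxyphenyl)butan-1-one; 20 iodomethane
Product: 21 2-butanoyl-3,5-dihydroxy-4,4-dimethylcyclohexa-2,5-dien-1-one (butyrylfilicinic acid)
Conditions: NaOMe (3 equiv), MeI (2.2 equiv), MeOH, 0 °C to rt; aq HCl
Reagents that add atoms: iodomethane (20), CI
Why: Base-mediated C-methylation of the acylphloroglucinol anion, the classical entry to acylfilicinic acids, in which the soft electrophile attacks ring carbon and the second methyl enters the already methylated carbon to give the dearomatised, strongly acidic β-triketone.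

Step 11
Reactants: 17 1-[2,4-dihydroxy-5-(hydroxymethyl)-3,6-dimethylphenyl]butan-1-one; 21 2-butanoyl-3,5-dihydroxy-4,4-dimethylcyclohexa-2,5-dien-1-one
Product: 23 2-butanoyl-6-[(3-butanoyl-4,6-dihydroxy-2,5-dimethylphenyl)methyl]-3,5-dihydroxy-4,4-dimethylcyclohexa-2,5-dien-1-one, via ortho-quinone methide 22 (not isolated)
Conditions: TsOH·H2O (10 mol %), MeCN, rt; 21 in slight excess
Reagents that add atoms: none
Why: Acid-catalysed dehydration of the 2,4-dihydroxybenzyl alcohol gives an ortho-quinone methide that is trapped in a Michael addition by the only unsubstituted enolic carbon of ring A, rearomatisation of ring B driving the reaction; ring B has no free ring carbon left for self-condensation.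

**Compound list**

1 | (tert-butyldimethylsilyloxy)acetaldehyde | CC(C)(C)[Si](C)(C)OCC=O | starting material
2 | 2-(triphenylphosphoranylidene)propanal | CC(C=O)=P(c1ccccc1)(c1ccccc1)c1ccccc1 | starting material
3 | (E)-4-(tert-butyldimethylsilyloxy)-2-methylbut-2-enal | O=C/C(C)=C/CO[Si](C)(C)C(C)(C)C | intermediate
4 | ethynylmagnesium bromide (THF solution) | C#C[Mg]Br | starting material
5 | rac-(E)-6-(tert-butyldimethylsilyloxy)-4-methylhex-4-en-1-yn-3-ol | C#CC(O)/C(C)=C/CO[Si](C)(C)C(C)(C)C | intermediate
6 | butanoyl chloride | CCCC(=O)Cl | starting material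
7 | rac-(E)-6-(tert-butyldimethylsilyloxy)-4-methylhex-4-en-1-yn-3-yl butanoate | C#CC(OC(=O)CCC)/C(C)=C/CO[Si](C)(C)C(C)(C)C | intermediate
8 | carbon monoxide | [C-]#[O+] | starting material
9 | (3E,5E)-3-butanoyloxy-7-(tert-butyldimethylsilyloxy)-5-methylhepta-1,3,5-trien-1-one (dienylketene, ketene carbon cis to C5 across C3=C4) | O=C=C/C(OC(=O)CCC)=C\C(C)=C\CO[Si](C)(C)C(C)(C)C | intermediate
10 | rac-3-butanoyloxy-6-(tert-butyldimethylsilyloxymethyl)-5-methylcyclohexa-2,4-dien-1-one | O=C1C=C(OC(=O)CCC)C=C(C)C1CO[Si](C)(C)C(C)(C)C | intermediate
11 | 4-(tert-butyldimethylsilyloxymethyl)-3-hydroxy-5-methylphenyl butanoate | CCCC(=O)Oc1cc(O)c(CO[Si](C)(C)C(C)(C)C)c(C)c1 | intermediate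
12 | dimethyl sulfide | CSC | starting material
13 | [3-butanoyloxy-6-(tert-butyldimethylsilyloxymethyl)-5-methylphenoxy]dimethylsulfonium chloride | CCCC(=O)Oc1cc(C)c(CO[Si](C)(C)C(C)(C)C)c(O[S+](C)C)c1.[Cl-] | intermediate
14 | 4-(tert-butyldimethylsilyloxymethyl)-3-hydroxy-5-methyl-2-(methylsulfanylmethyl)phenyl butanoate | CCCC(=O)Oc1cc(C)c(CO[Si](C)(C)C(C)(C)C)c(O)c1CSC | intermediate
15 | 4-(tert-butyldimethylsilyloxymethyl)-3-hydroxy-2,5-dimethylphenyl butanoate | CCCC(=O)Oc1cc(C)c(CO[Si](C)(C)C(C)(C)C)c(O)c1C | intermediate
16 | 1-[5-(tert-butyldimethylsilyloxymethyl)-2,4-dihydroxy-3,6-dimethylphenyl]butan-1-one | CCCC(=O)c1c(O)c(C)c(O)c(CO[Si](C)(C)C(C)(C)C)c1C | intermediate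
17 | 1-[2,4-dihydroxy-5-(hydroxymethyl)-3,6-dimethylphenyl]butan-1-one | CCCC(=O)c1c(O)c(C)c(O)c(CO)c1C | intermediate
18 | phloroglucinol | Oc1cc(O)cc(O)c1 | starting material
19 | 1-(2,4,6-trihydroxyphenyl)butan-1-one | CCCC(=O)c1c(O)cc(O)cc1O | intermediate
20 | iodomethane | CI | starting material
21 | 2-butanoyl-3,5-dihydroxy-4,4-dimethylcyclohexa-2,5-dien-1-one | CCCC(=O)C1=C(O)C(C)(C)C(O)=CC1=O | intermediate
22 | 4-butanoyl-3-hydroxy-2,5-dimethyl-6-methylidenecyclohexa-2,4-dien-1-one | CCCC(=O)C1=C(C)C(=C)C(=O)C(C)=C1O | intermediate
23 | 2-butanoyl-6-[(3-butanoyl-4,6-dihydroxy-2,5-dimethylphenyl)methyl]-3,5-dihydroxy-4,4-dimethylcyclohexa-2,5-dien-1-one | CCCC(=O)C1=C(O)C(C)(C)C(O)=C(Cc2c(C)c(C(=O)CCC)c(O)c(C)c2O)C1=O | target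

**Step count**

Total: 11 steps. Longest linear sequence: 9 steps (steps 1 to 8, then step 11); steps 9 and 10 form the two-step branch to ring A.

**Steps most likely to fail**

Step 7 (photo-Fries shift). The radical pair may leave the solvent cage and give the deacylated phenol instead of recombining at the crowded ortho carbon, and light may expel silanol from the ortho-hydroxybenzyl ether. The fallback sets out from 15 and moves the benzylic carbon to the aldehyde level, so that a thermal Lewis-acid Fries rearrangement can be used:
- Bu4NF/AcOH in THF should give 3-hydroxy-4-(hydroxymethyl)-2,5-dimethylphenyl butanoate F1.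
- MnO2 in CH2Cl2 should oxidise the salicyl alcohol to 4-formyl-3-hydroxy-2,5-dimethylphenyl butanoate F2.
- AlCl3 in chlorobenzene at 100 °C should shift the butanoyl group to the single free ring carbon, giving 5-butanoyl-2,4-dihydroxy-3,6-dimethylbenzaldehyde F3.
- One equivalent of NaBH4 in THF–EtOH at −30 °C should reduce the aldehyde in preference to the hindered, chelated ketone.

The fallback comes back to the route at 17.

Step 4 (carbonylative benzannulation). Rhodium may ionise the doubly activated propargylic-allylic ester, the alkyne may oligomerise before the carbene is carbonylated, or the butanoyl group may scramble between the two phenol oxygens. The fallback gives up the ring construction and sets out from butanoyl chloride 6 and a purchased arene: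
- 6 should acylate the non-chelated para hydroxyl of commercial 2,4-dihydroxy-6-methylbenzaldehyde F4 (Et3N, CH2Cl2, −20 °C) to give 4-formyl-3-hydroxy-5-methylphenyl butanoate F5.
- NaBH4 in THF–EtOH at −20 °C should reduce the aldehyde to 3-hydroxy-4-(hydroxymethyl)-5-methylphenyl butanoate F6.
- TBSCl/imidazole in DMF at 0 °C should silylate the primary alcohol in preference to the hindered phenol.

The fallback comes back to the route at 11.

Step 5 (sulfonium ylide ortho-alkylation). The ylide may alkylate oxygen to give the methylthiomethyl ether, or the sigmatropic shift may go to the substituted ortho carbon and stop at a blocked dienone. The fallback sets out from 11 and uses halogenation and cross-coupling: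
- Amine-catalysed ortho-bromination (N-bromosuccinimide, cat. i-Pr2NH, CH2Cl2, 0 °C) should give 2-bromo-4-(tert-butyldimethylsilyloxymethyl)-3-hydroxy-5-methylphenyl butanoate F7.
- Base-free Stille methylation (SnMe4, Pd(PPh3)4 as the source of zerovalent palladium, LiCl, DMF, 100 °C) should replace bromine by methyl without harming the aryl ester.

The fallback comes back to the route at 15, so 14 is bypassed.

**Further compounds**

F1 | step 7 | 3-hydroxy-4-(hydroxymethyl)-2,5-dimethylphenyl butanoate | CCCC(=O)Oc1cc(C)c(CO)c(O)c1C
F2 | step 7 | 4-formyl-3-hydroxy-2,5-dimethylphenyl butanoate | CCCC(=O)Oc1cc(C)c(C=O)c(O)c1C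
F3 | step 7 | 5-butanoyl-2,4-dihydroxy-3,6-dimethylbenzaldehyde | CCCC(=O)c1c(O)c(C)c(O)c(C=O)c1C
F4 | step 4 | 2,4-dihydroxy-6-methylbenzaldehyde (purchased, taken up by the fallback) | Cc1cc(O)cc(O)c1C=O
F5 | step 4 | 4-formyl-3-hydroxy-5-methylphenyl butanoate | CCCC(=O)Oc1cc(C)c(C=O)c(O)c1
F6 | step 4 | 3-hydroxy-4-(hydroxymethyl)-5-methylphenyl butanoate | CCCC(=O)Oc1cc(C)c(CO)c(O)c1
F7 | step 5 | 2-bromo-4-(tert-butyldimethylsilyloxymethyl)-3-hydroxy-5-methylphenyl butanoate | CCCC(=O)Oc1cc(C)c(CO[Si](C)(C)C(C)(C)C)c(O)c1Br
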